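## Retrosynthetic overview

1. Target 31 is cut last at the triene C2''–C3'' bond: Heck coupling of the core vinyl carbinol 22 with bromodienamide 30.
2. 22 comes from ketal removal after a copper-catalysed N-vinylation (ring C2–N bond) of dienamide 11 with α-iodoenone 20.
3. 20 comes from enone 19, made by a new enantioselective desymmetrising boronate oxa-Michael addition on the achiral p-quinol 15 (sets C-4 and C-5); 15 comes from 1,4-benzoquinone, ethynylmagnesium bromide and a Lindlar reduction.
4. 11 comes from two Wittig homologations of (R)-2-methylhexan-1-ol, itself from a copper-catalysed Kochi coupling; 30 comes from 5-bromodienoic acid (glutaconaldehyde potassium salt) and 2-aminocyclopentane-1,3-dione (cyclopentane-1,3-dione).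
5. Rings: both carbocycles are bought (benzoquinone, cyclopentane-1,3-dione) and no carbocycle is formed; only a temporary dioxaborolane (step 9) and then a dioxolane (step 10, opened in step 13) are closed on the six-membered ring.

Assumption: (S)-3-bromo-2-methylpropan-1-ol and glutaconaldehyde potassium salt are bought, and the cinchona-derived thiourea is defined as the pseudo-enantiomer that gives the (4S,5R) series in step 9.

## Route

### Upper amide (fragment A)

Step 1
Reactants: 1 (S)-3-bromo-2-methylpropan-1-ol; 2 n-propylmagnesium bromide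
Product: 3 (R)-2-methylhexan-1-ol
Conditions: 2 (2.3 equiv), Li2CuCl4 (3 mol%), THF, −78 → 0 °C; then H2O
Reagents that add atoms: none
Why: Copper-catalysed Kochi sp3–sp3 cross-coupling, in which the first equivalent of Grignard reagent forms the magnesium alkoxide and the second displaces the primary bromide; the stereocentre is a spectator (S to R is only a change of CIP priorities).

Step 2
Reactants: 3 (R)-2-methylhexan-1-ol
Product: 5 ethyl (2E,4R)-2,4-dimethyloct-2-enoate, via (R)-2-methylhexanal 4 (not isolated)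
Conditions: TEMPO (10 mol%), PhI(OAc)2 (1.05 equiv), CH2Cl2, rt, 3 h; then Ph3P=C(Me)CO2Et (1.5 equiv), rt → 40 °C, 16 h
Reagents that add atoms: ethyl 2-(triphenylphosphoranylidene)propanoate, CCOC(=O)C(C)=P(c1ccccc1)(c1ccccc1)c1ccccc1
Why: One-pot TEMPO/PhI(OAc)2 oxidation and Wittig olefination, so the epimerisable α-chiral aldehyde is trapped as it forms and the stabilised ylide gives the (E)-trisubstituted enoate.

Step 3
Reactants: 5 ethyl (2E,4R)-2,4-dimethyloct-2-enoate
Product: 6 (2E,4R)-2,4-dimethyloct-2-en-1-ol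
Conditions: diisobutylaluminium hydride (2.3 equiv), CH2Cl2, −78 °C; aq. potassium sodium tartrate
Reagents that add atoms: none
Why: Diisobutylaluminium hydride 1,2-reduction of the conjugated ester to the allylic alcohol, with no effect on alkene geometry or the stereocentre.

Step 4
Reactants: 6 (2E,4R)-2,4-dimethyloct-2-en-1-ol
Product: 8 ethyl (2E,4E,6R)-2,4,6-trimethyldeca-2,4-dienoate, via (2E,4R)-2,4-dimethyloct-2-enal 7 (not isolated)
Conditions: activated MnO2 (15 equiv), Ph3P=C(Me)CO2Et (1.5 equiv), toluene, 80 °C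
Reagents that add atoms: ethyl 2-(triphenylphosphoranylidene)propanoate, CCOC(=O)C(C)=P(c1ccccc1)(c1ccccc1)c1ccccc1
Why: Tandem MnO2 allylic oxidation and Wittig olefination, in which the enal is intercepted in situ by the stabilised ylide to give the (2E,4E)-dienoate under neutral conditions.

Step 5
Reactants: 8 ethyl (2E,4E,6R)-2,4,6-trimethyldeca-2,4-dienoate
Product: 9 (2E,4E,6R)-2,4,6-trimethyldeca-2,4-dienoic acid
Conditions: LiOH·H2O (5 equiv), THF–MeOH–H2O (3:1:1), 45 °C; then 1 M HCl to pH 3
Reagents that add atoms: lithium hydroxide, [Li+].[OH-]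
Why: Ester saponification; the trisubstituted diene and the remote stereocentre are inert to hydroxide.

Step 6
Reactants: 9 (2E,4E,6R)-2,4,6-trimethyldeca-2,4-dienoic acid
Product: 11 (2E,4E,6R)-2,4,6-trimethyldeca-2,4-dienamide, via acyl imidazolide 10 (not isolated)
Conditions: 1,1′-carbonyldiimidazole (1.3 equiv), THF, rt, 2 h; then 28% aq. NH3, 0 °C → rt
Reagents that add atoms: ammonia, N
Why: Carbonyldiimidazole activation followed by aminolysis of the acyl imidazolide gives the primary amide without touching the diene.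

### Core (fragment B)

Step 7
Reactants: 12 1,4-benzoquinone; 13 ethynylmagnesium bromide
Product: 14 4-ethynyl-4-hydroxycyclohexa-2,5-dien-1-one
Conditions: 12 (1.3 equiv) in THF, −78 °C, slow addition of 13 (0.5 M in THF), → −20 °C; then H2O
Reagents that add atoms: none
Why: 1,2-Addition of an alkynyl Grignard reagent to one quinone carbonyl (alkynyl metals are poor single-electron donors, so carbonyl addition wins over quinone reduction, and inverse addition limits bis-addition) gives the achiral p-quinol.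

Step 8
Reactants: 14 4-ethynyl-4-hydroxycyclohexa-2,5-dien-1-one
Product: 15 4-ethenyl-4-hydroxycyclohexa-2,5-dien-1-one
Conditions: H2 (1 atm, 1.0 equiv uptake), Pd on CaCO3 poisoned with Pb(OAc)2 (Lindlar catalyst), quinoline (0.2 equiv), EtOAc, rt
Reagents that add atoms: none
Why: Lindlar semi-hydrogenation reduces the terminal alkyne much faster than the electron-poor dienone alkenes on the poisoned catalyst.

Step 9
Reactants: 15 4-ethenyl-4-hydroxycyclohexa-2,5-dien-1-one
Product: 17 (3aR,7aS)-7a-ethenyl-2-phenyl-3a,4-dihydro-1,3,2-benzodioxaborol-5(7aH)-one, via boronic hemiester 16 (not isolated)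
Conditions: PhB(OH)2 (1.2 equiv), 3,5-bis(trifluoromethyl)phenyl thiourea of either 9-amino-9-deoxy-epi-quinine or 9-amino-9-deoxy-epi-quinidine (10 mol%, whichever pseudo-enantiomer delivers 3aR,7aS), 4 Å MS, toluene, 0 °C → rt, 24–48 h; filtered and used crude
Reagents that add atoms: phenylboronic acid, OB(O)c1ccccc1
Why: Proposed new method: an amine–thiourea-catalysed, boronic-acid-templated desymmetrising oxa-Michael addition, in which PhB(OH)2 esterifies the tertiary OH to hemiester 16, the quinuclidine nitrogen of the catalyst binds boron to give a chiral tetrahedral boronate whose B–OH is the nucleophile while the thiourea hydrogen-bonds the dienone carbonyl, so that oxygen is delivered intramolecularly (5-exo, therefore cis to the C-4 oxygen) to only one of the two enantiotopic β-carbons, which fixes C-5 as R and thereby C-4 as S; the closest known reaction type is the amine–thiourea/arylboronic acid oxy-Michael ("chiral hydroxide") addition to acyclic γ-hydroxy enones, which to my knowledge has not been used to distinguish the two enone arms of a prochiral p-quinol.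

Step 10
Reactants: 17 (3aR,7aS)-7a-ethenyl-2-phenyl-3a,4-dihydro-1,3,2-benzodioxaborol-5(7aH)-one
Product: 19 (3aR,7aS)-7a-ethenyl-2,2-dimethyl-3a,4-dihydro-1,3-benzodioxol-5(7aH)-one, via diol 18 (not isolated)
Conditions: pinacol (1.3 equiv), 2,2-dimethoxypropane (10 equiv), PPTS (10 mol%), acetone, rt
Reagents that add atoms: 2,2-dimethoxypropane, COC(C)(C)OC
Why: Boronate transesterification to pinacol releases the cis-diol, which is ketalised at once under mild acid (acetonide formation); no stereocentre is touched and the base-sensitive β-hydroxy ketone is masked.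

Step 11
Reactants: 19 (3aR,7aS)-7a-ethenyl-2,2-dimethyl-3a,4-dihydro-1,3-benzodioxol-5(7aH)-one
Product: 20 (3aR,7aS)-7a-ethenyl-6-iodo-2,2-dimethyl-3a,4-dihydro-1,3-benzodioxol-5(7aH)-one
Conditions: I2 (2 equiv), DMAP (20 mol%), pyridine–CH2Cl2 (1:1), 0 °C → rt, dark; aq. Na2S2O3 wash
Reagents that add atoms: iodine, II
Why: Johnson α-iodination of the enone (reversible conjugate addition of the pyridine base, iodination of the enolate, E1cB loss of the base), which leaves the isolated vinyl group and the ketal alone and permanently differentiates the two former enone arms.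

### First union and deprotection

Step 12
Reactants: 20 (3aR,7aS)-7a-ethenyl-6-iodo-2,2-dimethyl-3a,4-dihydro-1,3-benzodioxol-5(7aH)-one; 11 (2E,4E,6R)-2,4,6-trimethyldeca-2,4-dienamide
Product: 21 (2E,4E,6R)-N-[(3aR,7aS)-7a-ethenyl-2,2-dimethyl-5-oxo-3a,4,5,7a-tetrahydro-1,3-benzodioxol-6-yl]-2,4,6-trimethyldeca-2,4-dienamide
Conditions: 11 (1.2 equiv), CuI (10 mol%), N,N′-dimethylethylenediamine (20 mol%), K2CO3 (2 equiv), toluene, 70 °C, Ar
Reagents that add atoms: none
Why: Goldberg–Buchwald copper-catalysed N-vinylation of a primary amide with an activated α-iodoenone forms the ring C2–N bond; cine-substitution is blocked because the β-carbon sits next to the quaternary centre, and the mild heterogeneous base spares the β-alkoxy ketone.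

Step 13
Reactants: 21 (2E,4E,6R)-N-[(3aR,7aS)-7a-ethenyl-2,2-dimethyl-5-oxo-3a,4,5,7a-tetrahydro-1,3-benzodioxol-6-yl]-2,4,6-trimethyldeca-2,4-dienamide
Product: 22 (2E,4E,6R)-N-[(3S,4R)-3-ethenyl-3,4-dihydroxy-6-oxocyclohex-1-en-1-yl]-2,4,6-trimethyldeca-2,4-dienamide
Conditions: AcOH–H2O (4:1), 45 °C
Reagents that add atoms: none
Why: Mild acid hydrolysis of the isopropylidene ketal, done before the triene is built so that the tertiary carbinol is only a simple vinyl carbinol and does not ionise.

### Lower amide (fragment C)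

Step 14
Reactants: 23 cyclopentane-1,3-dione
Product: 24 2-(hydroxyimino)cyclopentane-1,3-dione
Conditions: NaNO2 (1.05 equiv), 1 M aq. HCl, 0 °C
Reagents that add atoms: sodium nitrite, [Na+].[O-]N=O
Why: Nitrosation of the enolised 1,3-dione at C-2, followed by tautomerisation to the oxime.

Step 15
Reactants: 24 2-(hydroxyimino)cyclopentane-1,3-dione
Product: 25 2-amino-3-hydroxycyclopent-2-en-1-one hydrochloride
Conditions: H2 (3 atm), 10% Pd/C, HCl (1.1 equiv), MeOH, rt
Reagents that add atoms: hydrogen chloride, Cl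
Why: Catalytic hydrogenolysis of the oxime N–O bond and reduction to the amine, trapped as the stable hydrochloride; the enolised dione is not reduced.

Step 16
Reactants: 26 potassium (1E,3E)-5-oxopenta-1,3-dien-1-olate
Product: 27 (2E,4E)-5-bromopenta-2,4-dienal
Conditions: PPh3 (1.1 equiv), Br2 (1.1 equiv), CH2Cl2, 0 °C; then 26, 0 °C → rt
Reagents that add atoms: bromine, BrBr
Why: Deoxybromination of a vinylogous carboxylate: the enolate oxygen attacks the bromophosphonium, and bromide addition–elimination expels Ph3P=O to give the thermodynamic (2E,4E)-bromodienal.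

Step 17
Reactants: 27 (2E,4E)-5-bromopenta-2,4-dienal
Product: 28 (2E,4E)-5-bromopenta-2,4-dienoic acid
Conditions: NaClO2 (1.5 equiv), NaH2PO4 (2 equiv), 2-methylbut-2-ene (10 equiv), t-BuOH–H2O, 0 °C → rt
Reagents that add atoms: sodium chlorite, [Na+].[O-]Cl=O
Why: Pinnick oxidation converts the enal to the acid without touching the vinyl bromide or the alkene geometry, the scavenger alkene removing HOCl.

Step 18
Reactants: 28 (2E,4E)-5-bromopenta-2,4-dienoic acid; 25 2-amino-3-hydroxycyclopent-2-en-1-one hydrochloride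
Product: 30 (2E,4E)-5-bromo-N-(2-hydroxy-5-oxocyclopent-1-en-1-yl)penta-2,4-dienamide, via acid chloride 29 (not isolated)
Conditions: (COCl)2 (1.2 equiv), DMF (cat.), CH2Cl2, 0 °C → rt, concentrate; then 25 (1.1 equiv), Et3N (3.2 equiv), DMF–CH2Cl2, 0 °C → rt; dilute HCl work-up
Reagents that add atoms: none
Why: Acid chloride formation and N-acylation; any enol ester formed first rearranges by O-to-N acyl transfer to the more stable amide.

### Final union

Step 19
Reactants: 22 (2E,4E,6R)-N-[(3S,4R)-3-ethenyl-3,4-dihydroxy-6-oxocyclohex-1-en-1-yl]-2,4,6-trimethyldeca-2,4-dienamide; 30 (2E,4E)-5-bromo-N-(2-hydroxy-5-oxocyclopent-1-en-1-yl)penta-2,4-dienamide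
Product: 31 (2E,4E,6R)-N-[(3S,4R)-3,4-dihydroxy-3-[(1E,3E,5E)-7-[(2-hydroxy-5-oxocyclopent-1-en-1-yl)amino]-7-oxohepta-1,3,5-trien-1-yl]-6-oxocyclohex-1-en-1-yl]-2,4,6-trimethyldeca-2,4-dienamide (the target)
Conditions: 30 (1.3 equiv), Pd(OAc)2 (10 mol%), Bu4NCl (1 equiv), NaHCO3 (3 equiv), DMF, 45 °C, Ar, dark; work-up at pH 4
Reagents that add atoms: none
Why: Mizoroki–Heck coupling under Jeffery conditions: zerovalent palladium formed in situ inserts into the activated dienyl C–Br bond and adds to the terminal carbon of the only monosubstituted alkene, and β-hydride elimination can occur only away from the quaternary carbinol, so the new alkene is E and the all-E triene results with both ring stereocentres untouched.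

## Compound list

1 | (S)-3-bromo-2-methylpropan-1-ol | BrC[C@@H](C)CO | starting material
2 | n-propylmagnesium bromide | CCC[Mg]Br | starting material
3 | (R)-2-methylhexan-1-ol | CCCC[C@@H](C)CO | intermediate
4 | (R)-2-methylhexanal | CCCC[C@@H](C)C=O | intermediate
5 | ethyl (2E,4R)-2,4-dimethyloct-2-enoate | CCCC[C@@H](C)/C=C(\C)C(=O)OCC | intermediate
6 | (2E,4R)-2,4-dimethyloct-2-en-1-ol | CCCC[C@@H](C)/C=C(\C)CO | intermediate
7 | (2E,4R)-2,4-dimethyloct-2-enal | CCCC[C@@H](C)/C=C(\C)C=O | intermediate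
8 | ethyl (2E,4E,6R)-2,4,6-trimethyldeca-2,4-dienoate | CCCC[C@@H](C)/C=C(C)/C=C(\C)C(=O)OCC | intermediate
9 | (2E,4E,6R)-2,4,6-trimethyldeca-2,4-dienoic acid | CCCC[C@@H](C)/C=C(C)/C=C(\C)C(=O)O | intermediate
10 | (2E,4E,6R)-1-(1H-imidazol-1-yl)-2,4,6-trimethyldeca-2,4-dien-1-one (acyl imidazolide) | CCCC[C@@H](C)/C=C(C)/C=C(\C)C(=O)n1ccnc1 | intermediate
11 | (2E,4E,6R)-2,4,6-trimethyldeca-2,4-dienamide | CCCC[C@@H](C)/C=C(C)/C=C(\C)C(N)=O | intermediate
12 | 1,4-benzoquinone | O=C1C=CC(=O)C=C1 | starting material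
13 | ethynylmagnesium bromide | C#C[Mg]Br | starting material
14 | 4-ethynyl-4-hydroxycyclohexa-2,5-dien-1-one | O=C1C=CC(O)(C#C)C=C1 | intermediate
15 | 4-ethenyl-4-hydroxycyclohexa-2,5-dien-1-one | O=C1C=CC(O)(C=C)C=C1 | intermediate
16 | 4-ethenyl-4-{[hydroxy(phenyl)boranyl]oxy}cyclohexa-2,5-dien-1-one (boronic hemiester) | O=C1C=CC(C=C)(OB(O)c2ccccc2)C=C1 | intermediate
17 | (3aR,7aS)-7a-ethenyl-2-phenyl-3a,4-dihydro-1,3,2-benzodioxaborol-5(7aH)-one (cis-fused cyclic phenylboronate) | O=C1C=C[C@]2(C=C)OB(c3ccccc3)O[C@@H]2C1 | intermediate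
18 | (4S,5R)-4-ethenyl-4,5-dihydroxycyclohex-2-en-1-one (cis-diol) | O=C1C=C[C@@](O)(C=C)[C@H](O)C1 | intermediate
19 | (3aR,7aS)-7a-ethenyl-2,2-dimethyl-3a,4-dihydro-1,3-benzodioxol-5(7aH)-one (acetonide of 18) | O=C1C=C[C@]2(C=C)OC(C)(C)O[C@@H]2C1 | intermediate
20 | (3aR,7aS)-7a-ethenyl-6-iodo-2,2-dimethyl-3a,4-dihydro-1,3-benzodioxol-5(7aH)-one | O=C1C(I)=C[C@]2(C=C)OC(C)(C)O[C@@H]2C1 | intermediate
21 | (2E,4E,6R)-N-[(3aR,7aS)-7a-ethenyl-2,2-dimethyl-5-oxo-3a,4,5,7a-tetrahydro-1,3-benzodioxol-6-yl]-2,4,6-trimethyldeca-2,4-dienamide | CCCC[C@@H](C)/C=C(C)/C=C(\C)C(=O)NC1=C[C@]2(C=C)OC(C)(C)O[C@@H]2CC1=O | intermediate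
22 | (2E,4E,6R)-N-[(3S,4R)-3-ethenyl-3,4-dihydroxy-6-oxocyclohex-1-en-1-yl]-2,4,6-trimethyldeca-2,4-dienamide | CCCC[C@@H](C)/C=C(C)/C=C(\C)C(=O)NC1=C[C@@](O)(C=C)[C@H](O)CC1=O | intermediate
23 | cyclopentane-1,3-dione | O=C1CCC(=O)C1 | starting material
24 | 2-(hydroxyimino)cyclopentane-1,3-dione | O=C1CCC(=O)C1=NO | intermediate
25 | 2-amino-3-hydroxycyclopent-2-en-1-one hydrochloride | Cl.NC1=C(O)CCC1=O | intermediate
26 | potassium (1E,3E)-5-oxopenta-1,3-dien-1-olate (glutaconaldehyde potassium salt) | [K+].[O-]/C=C/C=C/C=O | starting material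
27 | (2E,4E)-5-bromopenta-2,4-dienal | Br/C=C/C=C/C=O | intermediate
28 | (2E,4E)-5-bromopenta-2,4-dienoic acid | Br/C=C/C=C/C(=O)O | intermediate
29 | (2E,4E)-5-bromopenta-2,4-dienoyl chloride | Br/C=C/C=C/C(Cl)=O | intermediate
30 | (2E,4E)-5-bromo-N-(2-hydroxy-5-oxocyclopent-1-en-1-yl)penta-2,4-dienamide | Br/C=C/C=C/C(=O)NC1=C(O)CCC1=O | intermediate
31 | (2E,4E,6R)-N-[(3S,4R)-3,4-dihydroxy-3-[(1E,3E,5E)-7-[(2-hydroxy-5-oxocyclopent-1-en-1-yl)amino]-7-oxohepta-1,3,5-trien-1-yl]-6-oxocyclohex-1-en-1-yl]-2,4,6-trimethyldeca-2,4-dienamide | CCCC[C@@H](C)/C=C(C)/C=C(\C)C(=O)NC1=C[C@@](O)(/C=C/C=C/C=C/C(=O)NC2=C(O)CCC2=O)[C@H](O)CC1=O | target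

## Step count and risks

Total step count: 19.
Longest linear sequence: 9 steps (1, 2, 3, 4, 5, 6, 12, 13, 19).

The three steps most likely to fail:

**Step 9 (the proposed new desymmetrisation).** The risks are a racemic background oxa-Michael addition, modest enantioselectivity, and erosion of ee by retro-oxa-Michael addition before the arms are differentiated in step 11. The fallback sets out from 15 and comes back to the route at 19. It uses the known chiral-phosphoric-acid-catalysed acetalisation/oxa-Michael cascade of p-quinols: 15 and isobutyraldehyde, with the appropriate enantiomer of 3,3′-bis(2,4,6-triisopropylphenyl)-1,1′-binaphthyl-2,2′-diyl hydrogen phosphate (10 mol%) and 4 Å MS in 1,2-dichloroethane at 40 °C, give the cis-fused dioxolane (2S,3aR,7aS)-7a-ethenyl-2-(propan-2-yl)-3a,4-dihydro-1,3-benzodioxol-5(7aH)-one F1. Here the hemiacetal OH, not a boronate, is the tethered nucleophile, and the acetal centre is of no consequence. F1 is then exchanged with excess 2,2-dimethoxypropane in acetone (CSA cat., rt) to the acetonide 19, the aldehyde leaving as its dimethyl acetal.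

**Step 12 (copper-catalysed N-vinylation).** The risks are base-induced β-elimination of the ring oxygen, deiodination, and slow coupling of the α-branched conjugated amide. The fallback sets out from 19 and comes back at 21, and forms the C–N bond without a metal. Nucleophilic epoxidation of 19 (H2O2, K2CO3, MeOH, 0 °C) gives the 6,7-epoxide of 19 F2 (epoxide face not controlled, both isomers converge). NaN3/AcOH in DMF opens it at the carbon next to the ketone, and the β-hydroxy azide dehydrates (MsCl, Et3N if needed) to (3aR,7aS)-6-azido-7a-ethenyl-2,2-dimethyl-3a,4-dihydro-1,3-benzodioxol-5(7aH)-one F3. Staudinger reduction (PMe3, THF–H2O, 0 °C) gives (3aR,7aS)-6-amino-7a-ethenyl-2,2-dimethyl-3a,4-dihydro-1,3-benzodioxol-5(7aH)-one F4, which is acylated at once with acid 9 (EDC·HCl, HOAt, CH2Cl2) to give 21.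

**Step 19 (Heck coupling of two unprotected partners).** The risks are palladium binding by the acidic aminocyclopentenedione, isomerisation of the polyene, and slow oxidative addition of the bromide. The fallback sets out from 22 (with 30) and comes back at 31, replacing the Heck reaction by a boron cross-coupling. Cross-metathesis of 22 with vinylboronic acid pinacol ester (second-generation Hoveyda–Grubbs catalyst, RuCl2(H2IMes)(=CH-C6H4-2-OiPr), 10 mol%, CH2Cl2, 40 °C; the trisubstituted and conjugated alkenes do not take part) gives (2E,4E,6R)-N-[(3S,4R)-3,4-dihydroxy-6-oxo-3-[(E)-2-(4,4,5,5-tetramethyl-1,3,2-dioxaborolan-2-yl)ethenyl]cyclohex-1-en-1-yl]-2,4,6-trimethyldeca-2,4-dienamide F5. Suzuki–Miyaura coupling of F5 with 30 (Pd(PPh3)4, K3PO4, THF–H2O, rt, dark) then gives 31.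

## Further compounds

F1 | step 9 | (2S,3aR,7aS)-7a-ethenyl-2-(propan-2-yl)-3a,4-dihydro-1,3-benzodioxol-5(7aH)-one | O=C1C=C[C@]2(C=C)O[C@@H](C(C)C)O[C@@H]2C1
F2 | step 12 | 6,7-epoxide of 19: 7a-ethenyl-6,7-epoxy-2,2-dimethylhexahydro-1,3-benzodioxol-5-one, ring-fusion centres as in 19, epoxide face not controlled | O=C1C2OC2[C@]3(C=C)OC(C)(C)O[C@@H]3C1
F3 | step 12 | (3aR,7aS)-6-azido-7a-ethenyl-2,2-dimethyl-3a,4-dihydro-1,3-benzodioxol-5(7aH)-one | O=C1C(N=[N+]=[N-])=C[C@]2(C=C)OC(C)(C)O[C@@H]2C1
F4 | step 12 | (3aR,7aS)-6-amino-7a-ethenyl-2,2-dimethyl-3a,4-dihydro-1,3-benzodioxol-5(7aH)-one | O=C1C(N)=C[C@]2(C=C)OC(C)(C)O[C@@H]2C1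
F5 | step 19 | (2E,4E,6R)-N-[(3S,4R)-3,4-dihydroxy-6-oxo-3-[(E)-2-(4,4,5,5-tetramethyl-1,3,2-dioxaborolan-2-yl)ethenyl]cyclohex-1-en-1-yl]-2,4,6-trimethyldeca-2,4-dienamide | CCCC[C@@H](C)/C=C(C)/C=C(\C)C(=O)NC1=C[C@@](O)(/C=C/B2OC(C)(C)C(C)(C)O2)[C@H](O)CC1=O
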